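- I had no constants for cedar, so I turned its readings into times and set them in order, fastest first.

in all of them: substrate 0.80 M
- cedar: reagent 0.76 M; capture agent 0.040 M; free catalyst 8 mM; the very flask that is asked about, followed so far
- larch: reagent 0.76 M; capture agent 0.040 M; free catalyst 12 mM; run made earlier
- flask: reagent 0.760 M; capture agent 0.0400 M; free catalyst 8.0 mM; time 10 min

- cedar (time / min: product / %): 1.33: 51.5; 2.50: 61.5; 4.00: 66.9; 5.00: 68.8; 6.00: 70.3
- larch (time / s: product / %): 10.0: 21.4; 30.0: 41.1; 60.0: 56.1; 80.0: 61.2; 120: 66.8

(standard deviation of a reading: 0.5 percentage points)

- Friday's: change nothing and wait 10 min more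
- Saturday's: at 10 min take out 90 % of the product then present, then wait 10 min
- Tuesday's: at 10 min add reagent, 100 % of the amount charged, then wait 10 min
- Monday's: at 10 min add free catalyst, 50.0 % of the amount charged, then wait 10 min

- product that was removed still counts
- the numbers in the tables scatter by 0.5 percentage points (one standard deviation)
- additions bring no volume worth counting

- product, in percent of the substrate first charged, at 10 min
- which option adds most product ("none" when 2 percentage points or less is all one gets) (Friday's / Saturday's / Tuesday's / Monday's / none)
- product present, with what was taken out counted in, in percent of the substrate first charged, after Friday's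
- product present, with what was taken out counted in, in percent of the substrate first charged, after Saturday's

- Fastest rung: larch made 21.4 % in 10.0 s, and that rate, scaled down to cedar's catalyst, would convert the whole charge in 1.17 min.
- Second rung: cedar's product rate, in fractions of the charge, fell from 0.0360 /min to 0.0170 /min, which gives a dying time of 2.33 min, a reading carrying the scatter of 0.5 percentage points, and longer than the first rung.
- I took this fading for loss of catalyst, because cedar stood at 70.3 %, below the 95.0 % that the reagent charge allows.
- Slowest rung: the asked time is 4.29 dying times, so cedar should be close to its plateau. The reading at 5.00 min plus a tail of 4 points gives 72.8 %, and my figure at 10 min is 72.3 %.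
- The rule I carry is the catalyst's budget, the turnover number: plateau product per catalyst charged, 72.8 for a charge of 8 mM.
- Waiting has 0.46 points to give, less than the margin. Saturday's and Tuesday's add nothing to the catalyst's budget, and I put no figure on them. The reagent charge leaves 22 points above my plateau, and Monday's dose is priced at 36 points, more than that, so I chose Monday's.
- The forecast, whose grounds were “So the catalyst is dying, with a lifetime of roughly 160 s”, gave 71.8 %, Monday's, 72.2 % and 72.2 %. Its figure for now lies below mine.
- The flask gave 72.4 % and Monday's, with gains of 0.89 points for Friday's, 4.4 points for Saturday's, 3.9 points for Tuesday's and 8.3 points for Monday's, and 73.3 % and 76.8 % for the two asked totals.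

    catalyst intermediate A + product → spent catalyst (k = 0.0230 /M/s)
    catalyst intermediate A → catalyst intermediate B (k = 260 /s)
    catalyst intermediate C + capture agent → trapped intermediate (k = 1.80 /M/s)
    catalyst intermediate C ⇌ free catalyst + product (K = 0.550 M, k = 150 /s)
    reagent + free catalyst ⇌ catalyst intermediate A (K = 1.00 /M, k = 8.70 /M/s)
    substrate + catalyst intermediate B ⇌ catalyst intermediate C (K = 0.530 /M, k = 3.60 /M/s)

- In the flask, product per catalyst charged stood at 72.4 at 10 min and 73.4 at 100 min, against the budget of 72.8. The neighbour with 1.4 M of substrate has the same catalyst charge, so the budget allows it 0.582 M of product, or 41.6 % of its substrate. That neighbour gave 41.9 %, with 99.7 % of its catalyst trapped and 58 % of its substrate left.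

The runs come from a simulation with constants of no real substance; the scatter is artificial.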